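## Retrosynthetic overview

1. Eriolangin 30 ⇐ hydroxy α-methylene lactone 26 + angelic acid 27 (last bond made); the exo-methylene comes from Mannich methylenation of lactone 22, the γ-lactone from cis-hydroxy tert-butyl ester 20.
2. 20 ⇐ β-hydroxy enone 19 by hydroxyl-directed 1,3-anti reduction; the ring CH2OH ⇐ vinylogous triflate 16 by Stille coupling.
3. Key C–C bond (ring carbon to the side-chain CH(CH3)): catalyst-controlled intermolecular Michael addition of cyclic 1,3-dione 10 to crotonaldehyde 11.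
4. Dione 10 ⇐ Claisen ring closure of keto diester 9 ⇐ dimethyl (S)-malate 1 + tert-butyl bromoacetate 2 (Fráter–Seebach alkylation sets the two future ring-fusion centres).
5. Ring order: the cyclohexane ring is closed first (step 8), the γ-lactone second (step 18).

Assumption: the 2-substituted cyclohexane-1,3-diones 12–15 are drawn as one enol tautomer; 12 is in practice a mixture with its cyclic hemiacetals, all of which react as the open aldehyde in step 10.

## Route

Step 1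
Reactants: 1 dimethyl (S)-malate; 2 tert-butyl bromoacetate
Product: 3 (2S,3R)-hydroxy triester
Conditions: LiN(iPr)2 (2.2 equiv), THF, −78 → −20 °C; then 2, −78 → −10 °C; aq. NH4Cl
Reagents that add atoms: none
Why: Fráter–Seebach alkylation, in which the chelated lithium alkoxide–enolate dianion is alkylated on the face anti to the C2 oxygen to give the (2S,3R) product, fixing the centres that become C7a and C3a of the lactone.

Step 2
Reactants: 3 (2S,3R)-hydroxy triester
Product: 4 1,2-diol diester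
Conditions: BH3·SMe2 (1.05 equiv), NaBH4 (5 mol %), THF, 0 °C → rt; then H2O
Reagents that add atoms: none
Why: Chelation-controlled borane reduction (Saito conditions), in which the alkoxyborane formed at the free hydroxyl reduces only the adjacent α-hydroxy methyl ester through a five-membered ring and leaves the other two esters.

Step 3
Reactants: 4 1,2-diol diester
Product: 5 primary tosylate
Conditions: TsCl (1.05 equiv), Et3N, Bu2SnO (2 mol %), CH2Cl2, 0 °C
Reagents that add atoms: p-toluenesulfonyl chloride, Cc1ccc(cc1)S(Cl)(=O)=O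
Why: Stannylene-acetal-catalysed sulfonylation selects the primary hydroxyl of the 1,2-diol.

Step 4
Reactants: 5 primary tosylate
Product: 6 terminal epoxide
Conditions: K2CO3, MeOH, 0 °C
Reagents that add atoms: none
Why: Intramolecular Williamson (SN2) displacement of the primary tosylate by the neighbouring alkoxide closes the epoxide without touching either stereocentre.

Step 5
Reactants: 6 terminal epoxide
Product: 7 homoallylic alcohol
Conditions: CH2=C(CH3)MgBr (2 equiv), CuI (10 mol %), THF, −40 °C; aq. NH4Cl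
Reagents that add atoms: isopropenylmagnesium bromide, C=C(C)[Mg]Br
Why: Copper-catalysed Grignard opening of the epoxide at its unsubstituted carbon (SN2) is faster than addition to the esters at low temperature and leaves the carbinol centre unchanged.

Step 6
Reactants: 7 homoallylic alcohol
Product: 8 TBS ether
Conditions: TBSOTf, 2,6-lutidine, CH2Cl2, −78 °C
Reagents that add atoms: tert-butyldimethylsilyl trifluoromethanesulfonate, CC(C)(C)[Si](C)(C)OS(=O)(=O)C(F)(F)F
Why: Silyl triflate silylation of the hindered secondary alcohol blocks lactonisation onto the tert-butyl ester in the basic steps that follow.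

Step 7
Reactants: 8 TBS ether
Product: 9 methyl ketone diester
Conditions: O3, CH2Cl2/MeOH, −78 °C; then PPh3
Reagents that add atoms: ozone, [O-][O+]=O
Why: Ozonolysis with reductive work-up cleaves the only alkene (1,1-disubstituted) to the methyl ketone.

Step 8
Reactants: 9 methyl ketone diester
Product: 10 silyloxy cyclohexane-1,3-dione
Conditions: LiN(SiMe3)2 (2.3 equiv), THF, −78 → 0 °C; aq. NH4Cl
Reagents that add atoms: none
Why: Intramolecular Claisen condensation, in which the kinetic methyl-ketone enolate attacks the methyl ester (6-exo-trig) and is driven by formation of the stabilised dione enolate, so no enolate forms at the two stereogenic ring carbons.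

Step 9
Reactants: 10 silyloxy cyclohexane-1,3-dione; 11 crotonaldehyde
Product: 12 Michael adduct (enol aldehyde)
Conditions: (R)-2-[diphenyl(trimethylsilyloxy)methyl]pyrrolidine (20 mol %), PhCO2H (20 mol %), CH2Cl2, 0 °C → rt
Reagents that add atoms: none
Why: Iminium-catalysed intermolecular Michael addition, in which the diphenyl(silyloxy)methyl group of the (R)-catalyst shields one face of the E-iminium ion of 11 so that the dione carbon adds to the open face and sets the methyl-bearing centre as (S) under catalyst control, while hemiacetal formation stops a second addition.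

Step 10
Reactants: 12 Michael adduct (enol aldehyde)
Product: 13 terminal alkene
Conditions: Ph3PCH3Br (3.5 equiv), KOtBu (3.3 equiv), THF, 0 °C → rt
Reagents that add atoms: methyltriphenylphosphonium bromide, C[P+](c1ccccc1)(c1ccccc1)c1ccccc1.[Br-]
Why: Wittig methylenation of the aldehyde, which is released from its hemiacetal once the excess ylide has deprotonated the dione to its unreactive enolate.

Step 11
Reactants: 13 terminal alkene
Product: 14 primary alcohol
Conditions: 9-BBN (3 equiv), THF, 0 °C → rt; then H2O2, pH 7 phosphate buffer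
Reagents that add atoms: hydrogen peroxide, OO
Why: Anti-Markovnikov hydroboration–oxidation of the terminal alkene, the acidic enol using one equivalent of borane as an O-boryl enol ether that protects the dione.

Step 12
Reactants: 14 primary alcohol
Product: 15 side-chain TBDPS ether
Conditions: TBDPSCl (1.1 equiv), imidazole, CH2Cl2, 0 °C; aqueous work-up
Reagents that add atoms: tert-butyl(chloro)diphenylsilane, CC(C)(C)[Si](Cl)(c1ccccc1)c1ccccc1
Why: Silylation of the primary alcohol, any silyl enol ether of the dione being hydrolysed on work-up.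

Step 13
Reactants: 15 side-chain TBDPS ether
Product: 16 vinylogous triflate
Conditions: Tf2O (1.1 equiv), pyridine, CH2Cl2, −78 → −40 °C
Reagents that add atoms: trifluoromethanesulfonic anhydride, O=S(=O)(OS(=O)(=O)C(F)(F)F)C(F)(F)F
Why: O-sulfonylation of the dione enolate at the less hindered oxygen (next to the ring CH2, remote from the ring CH that carries the acetate arm), as 4-substituted cyclohexane-1,3-diones are O-functionalised at the remote oxygen.

Step 14
Reactants: 16 vinylogous triflate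
Product: 17 hydroxymethyl enone
Conditions: Bu3SnCH2OH (1.5 equiv), Pd(PPh3)4 (5 mol %), LiCl (3 equiv), 1,4-dioxane, 90 °C
Reagents that add atoms: (tributylstannyl)methanol, CCCC[Sn](CCCC)(CCCC)CO
Why: Migita–Kosugi–Stille coupling, in which zerovalent palladium inserts into the electron-poor vinyl triflate and the hydroxymethyl group is transferred from tin.

Step 15
Reactants: 17 hydroxymethyl enone
Product: 18 bis-TBDPS enone
Conditions: TBDPSCl, imidazole, DMF, rt
Reagents that add atoms: tert-butyl(chloro)diphenylsilane, CC(C)(C)[Si](Cl)(c1ccccc1)c1ccccc1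
Why: Silylation of the primary allylic alcohol so that only one hydroxyl is free for the directed reduction and the later acylation.

Step 16
Reactants: 18 bis-TBDPS enone
Product: 19 β-hydroxy enone
Conditions: HF·pyridine, pyridine, THF, 0 °C → rt
Reagents that add atoms: none
Why: Buffered HF·pyridine cleaves the secondary TBS ether much faster than the two TBDPS ethers and is non-basic, so the β-hydroxy ketone does not eliminate.

Step 17
Reactants: 19 β-hydroxy enone
Product: 20 anti-1,3-diol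
Conditions: Me4NBH(OAc)3 (5 equiv), MeCN/AcOH 1:1, −30 °C
Reagents that add atoms: none
Why: Evans–Saksena hydroxyl-directed reduction, in which the ring hydroxyl binds boron and delivers hydride to the same face of the enone carbonyl, giving the trans (1,3-anti) diol and setting the last ring stereocentre as (S).

Step 18
Reactants: 20 anti-1,3-diol
Product: 21 cis-fused hydroxy lactone
Conditions: NaH (10 mol %), THF, 0 °C → rt
Reagents that add atoms: none
Why: Alkoxide-catalysed lactonisation (5-exo-trig acyl substitution with loss of tert-butoxide), in which only the hydroxyl cis to the acetate arm can close an unstrained cis-fused γ-lactone.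

Step 19
Reactants: 21 cis-fused hydroxy lactone
Product: 22 TES ether lactone
Conditions: TESOTf, 2,6-lutidine, CH2Cl2, −78 °C
Reagents that add atoms: triethylsilyl trifluoromethanesulfonate, CC[Si](CC)(CC)OS(=O)(=O)C(F)(F)F
Why: Silyl triflate protection of the remaining allylic hydroxyl so that the lactone α-carbon is the only acidic site in the next step.

Step 20
Reactants: 22 TES ether lactone
Product: 23 α-(dimethylaminomethyl) lactone
Conditions: LiN(iPr)2 (1.3 equiv), THF, −78 °C; then CH2=NMe2 I (3 equiv), −78 °C → rt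
Reagents that add atoms: dimethyl(methylidene)ammonium iodide, C=[N+](C)C.[I-]
Why: Mannich reaction of the lactone lithium enolate with Eschenmoser's salt, the new α-centre being destroyed in the next step.

Step 21
Reactants: 23 α-(dimethylaminomethyl) lactone
Product: 25 α-methylene lactone TES ether, via quaternary ammonium iodide 24 (not isolated)
Conditions: MeI, MeOH, rt; then aq. NaHCO3, CH2Cl2, rt
Reagents that add atoms: none
Why: N-methylation followed by E1cB elimination of trimethylamine gives the exocyclic α-methylene (Eschenmoser methylenation).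

Step 22
Reactants: 25 α-methylene lactone TES ether
Product: 26 hydroxy α-methylene lactone
Conditions: HF·pyridine, pyridine, THF, 0 °C
Reagents that add atoms: none
Why: The TES ether is cleaved by buffered HF·pyridine far faster than the TBDPS ethers, under conditions that do not add to the α-methylene lactone.

Step 23
Reactants: 26 hydroxy α-methylene lactone; 27 angelic acid
Product: 29 angelate bis-TBDPS ether, via mixed anhydride 28 (not isolated)
Conditions: 2,4,6-Cl3C6H2COCl, Et3N, toluene, rt; then 26, toluene, 80 °C (no DMAP)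
Reagents that add atoms: none
Why: Yamaguchi-type mixed-anhydride esterification run without DMAP transfers the angeloyl group to the secondary alcohol without Z to E isomerisation to the tiglate.

Step 24
Reactants: 29 angelate bis-TBDPS ether
Product: 30 eriolangin
Conditions: HF·pyridine, pyridine, THF, 0 °C → rt
Reagents that add atoms: none
Why: HF·pyridine removes both TBDPS ethers under mildly acidic, non-nucleophilic conditions that the α-methylene lactone and the angelate tolerate.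

## Compound list

1 | dimethyl (2S)-2-hydroxybutanedioate (dimethyl (S)-malate) | COC(=O)[C@@H](O)CC(=O)OC | starting material
2 | tert-butyl 2-bromoacetate | CC(C)(C)OC(=O)CBr | starting material
3 | dimethyl (2S,3R)-3-[2-(tert-butoxy)-2-oxoethyl]-2-hydroxybutanedioate | COC(=O)[C@@H](O)[C@@H](CC(=O)OC(C)(C)C)C(=O)OC | intermediate
4 | 4-tert-butyl 1-methyl (2R)-2-[(1S)-1,2-dihydroxyethyl]butanedioate | OC[C@@H](O)[C@@H](CC(=O)OC(C)(C)C)C(=O)OC | intermediate
5 | 4-tert-butyl 1-methyl (2R)-2-[(1S)-1-hydroxy-2-(4-methylbenzenesulfonyloxy)ethyl]butanedioate | Cc1ccc(cc1)S(=O)(=O)OC[C@@H](O)[C@@H](CC(=O)OC(C)(C)C)C(=O)OC | intermediate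
6 | 4-tert-butyl 1-methyl (2R)-2-[(2S)-oxiran-2-yl]butanedioate | C1O[C@H]1[C@@H](CC(=O)OC(C)(C)C)C(=O)OC | intermediate
7 | 4-tert-butyl 1-methyl (2R)-2-[(1R)-1-hydroxy-3-methylbut-3-en-1-yl]butanedioate | C=C(C)C[C@@H](O)[C@@H](CC(=O)OC(C)(C)C)C(=O)OC | intermediate
8 | 4-tert-butyl 1-methyl (2R)-2-[(1R)-1-[(tert-butyldimethylsilyl)oxy]-3-methylbut-3-en-1-yl]butanedioate | C=C(C)C[C@@H](O[Si](C)(C)C(C)(C)C)[C@@H](CC(=O)OC(C)(C)C)C(=O)OC | intermediate
9 | 4-tert-butyl 1-methyl (2R)-2-[(1R)-1-[(tert-butyldimethylsilyl)oxy]-3-oxobutyl]butanedioate | CC(=O)C[C@@H](O[Si](C)(C)C(C)(C)C)[C@@H](CC(=O)OC(C)(C)C)C(=O)OC | intermediate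
10 | tert-butyl 2-[(1R,6R)-6-[(tert-butyldimethylsilyl)oxy]-2,4-dioxocyclohexyl]acetate | O=C1[C@H](CC(=O)OC(C)(C)C)[C@H](O[Si](C)(C)C(C)(C)C)CC(=O)C1 | intermediate
11 | (2E)-but-2-enal (crotonaldehyde) | C/C=C/C=O | starting material
12 | tert-butyl 2-[(1R,6R)-6-[(tert-butyldimethylsilyl)oxy]-4-hydroxy-2-oxo-3-[(2S)-4-oxobutan-2-yl]cyclohex-3-en-1-yl]acetate (enol form, in equilibrium with its cyclic hemiacetals) | O=C1[C@H](CC(=O)OC(C)(C)C)[C@H](O[Si](C)(C)C(C)(C)C)CC(O)=C1[C@@H](C)CC=O | intermediate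
13 | tert-butyl 2-[(1R,6R)-6-[(tert-butyldimethylsilyl)oxy]-4-hydroxy-2-oxo-3-[(2S)-pent-4-en-2-yl]cyclohex-3-en-1-yl]acetate | O=C1[C@H](CC(=O)OC(C)(C)C)[C@H](O[Si](C)(C)C(C)(C)C)CC(O)=C1[C@@H](C)CC=C | intermediate
14 | tert-butyl 2-[(1R,6R)-6-[(tert-butyldimethylsilyl)oxy]-4-hydroxy-3-[(2S)-5-hydroxypentan-2-yl]-2-oxocyclohex-3-en-1-yl]acetate | O=C1[C@H](CC(=O)OC(C)(C)C)[C@H](O[Si](C)(C)C(C)(C)C)CC(O)=C1[C@@H](C)CCCO | intermediate
15 | tert-butyl 2-[(1R,6R)-6-[(tert-butyldimethylsilyl)oxy]-3-[(2S)-5-[(tert-butyldiphenylsilyl)oxy]pentan-2-yl]-4-hydroxy-2-oxocyclohex-3-en-1-yl]acetate | O=C1[C@H](CC(=O)OC(C)(C)C)[C@H](O[Si](C)(C)C(C)(C)C)CC(O)=C1[C@@H](C)CCCO[Si](c2ccccc2)(c2ccccc2)C(C)(C)C | intermediate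
16 | tert-butyl 2-[(1R,6R)-6-[(tert-butyldimethylsilyl)oxy]-3-[(2S)-5-[(tert-butyldiphenylsilyl)oxy]pentan-2-yl]-2-oxo-4-[(trifluoromethanesulfonyl)oxy]cyclohex-3-en-1-yl]acetate | O=C1[C@H](CC(=O)OC(C)(C)C)[C@H](O[Si](C)(C)C(C)(C)C)CC(OS(=O)(=O)C(F)(F)F)=C1[C@@H](C)CCCO[Si](c2ccccc2)(c2ccccc2)C(C)(C)C | intermediate
17 | tert-butyl 2-[(1R,6R)-6-[(tert-butyldimethylsilyl)oxy]-3-[(2S)-5-[(tert-butyldiphenylsilyl)oxy]pentan-2-yl]-4-(hydroxymethyl)-2-oxocyclohex-3-en-1-yl]acetate | O=C1[C@H](CC(=O)OC(C)(C)C)[C@H](O[Si](C)(C)C(C)(C)C)CC(CO)=C1[C@@H](C)CCCO[Si](c2ccccc2)(c2ccccc2)C(C)(C)C | intermediate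
18 | tert-butyl 2-[(1R,6R)-6-[(tert-butyldimethylsilyl)oxy]-4-{[(tert-butyldiphenylsilyl)oxy]methyl}-3-[(2S)-5-[(tert-butyldiphenylsilyl)oxy]pentan-2-yl]-2-oxocyclohex-3-en-1-yl]acetate | O=C1[C@H](CC(=O)OC(C)(C)C)[C@H](O[Si](C)(C)C(C)(C)C)CC(CO[Si](c2ccccc2)(c2ccccc2)C(C)(C)C)=C1[C@@H](C)CCCO[Si](c2ccccc2)(c2ccccc2)C(C)(C)C | intermediate
19 | tert-butyl 2-[(1R,6R)-4-{[(tert-butyldiphenylsilyl)oxy]methyl}-3-[(2S)-5-[(tert-butyldiphenylsilyl)oxy]pentan-2-yl]-6-hydroxy-2-oxocyclohex-3-en-1-yl]acetate | O=C1[C@H](CC(=O)OC(C)(C)C)[C@H](O)CC(CO[Si](c2ccccc2)(c2ccccc2)C(C)(C)C)=C1[C@@H](C)CCCO[Si](c2ccccc2)(c2ccccc2)C(C)(C)C | intermediate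
20 | tert-butyl 2-[(1R,2S,6R)-4-{[(tert-butyldiphenylsilyl)oxy]methyl}-3-[(2S)-5-[(tert-butyldiphenylsilyl)oxy]pentan-2-yl]-2,6-dihydroxycyclohex-3-en-1-yl]acetate | O[C@H]1[C@H](CC(=O)OC(C)(C)C)[C@H](O)CC(CO[Si](c2ccccc2)(c2ccccc2)C(C)(C)C)=C1[C@@H](C)CCCO[Si](c2ccccc2)(c2ccccc2)C(C)(C)C | intermediate
21 | (3aS,4S,7aR)-6-{[(tert-butyldiphenylsilyl)oxy]methyl}-5-[(2S)-5-[(tert-butyldiphenylsilyl)oxy]pentan-2-yl]-4-hydroxy-3a,4,7,7a-tetrahydro-1-benzofuran-2(3H)-one | C1C(=O)O[C@@H]2CC(CO[Si](c3ccccc3)(c3ccccc3)C(C)(C)C)=C([C@@H](C)CCCO[Si](c3ccccc3)(c3ccccc3)C(C)(C)C)[C@@H](O)[C@H]12 | intermediate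
22 | (3aR,4S,7aR)-6-{[(tert-butyldiphenylsilyl)oxy]methyl}-5-[(2S)-5-[(tert-butyldiphenylsilyl)oxy]pentan-2-yl]-4-[(triethylsilyl)oxy]-3a,4,7,7a-tetrahydro-1-benzofuran-2(3H)-one | C1C(=O)O[C@@H]2CC(CO[Si](c3ccccc3)(c3ccccc3)C(C)(C)C)=C([C@@H](C)CCCO[Si](c3ccccc3)(c3ccccc3)C(C)(C)C)[C@@H](O[Si](CC)(CC)CC)[C@H]12 | intermediate
23 | (3aR,4S,7aR)-6-{[(tert-butyldiphenylsilyl)oxy]methyl}-5-[(2S)-5-[(tert-butyldiphenylsilyl)oxy]pentan-2-yl]-3-[(dimethylamino)methyl]-4-[(triethylsilyl)oxy]-3a,4,7,7a-tetrahydro-1-benzofuran-2(3H)-one (both C3 epimers) | CN(C)CC1C(=O)O[C@@H]2CC(CO[Si](c3ccccc3)(c3ccccc3)C(C)(C)C)=C([C@@H](C)CCCO[Si](c3ccccc3)(c3ccccc3)C(C)(C)C)[C@@H](O[Si](CC)(CC)CC)[C@H]12 | intermediate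
24 | {[(3aR,4S,7aR)-6-{[(tert-butyldiphenylsilyl)oxy]methyl}-5-[(2S)-5-[(tert-butyldiphenylsilyl)oxy]pentan-2-yl]-2-oxo-4-[(triethylsilyl)oxy]-2,3,3a,4,7,7a-hexahydro-1-benzofuran-3-yl]methyl}trimethylammonium iodide | C[N+](C)(C)CC1C(=O)O[C@@H]2CC(CO[Si](c3ccccc3)(c3ccccc3)C(C)(C)C)=C([C@@H](C)CCCO[Si](c3ccccc3)(c3ccccc3)C(C)(C)C)[C@@H](O[Si](CC)(CC)CC)[C@H]12.[I-] | intermediate
25 | (3aR,4S,7aR)-6-{[(tert-butyldiphenylsilyl)oxy]methyl}-5-[(2S)-5-[(tert-butyldiphenylsilyl)oxy]pentan-2-yl]-3-methylidene-4-[(triethylsilyl)oxy]-3a,4,7,7a-tetrahydro-1-benzofuran-2(3H)-one | C=C1C(=O)O[C@@H]2CC(CO[Si](c3ccccc3)(c3ccccc3)C(C)(C)C)=C([C@@H](C)CCCO[Si](c3ccccc3)(c3ccccc3)C(C)(C)C)[C@@H](O[Si](CC)(CC)CC)[C@H]12 | intermediate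
26 | (3aS,4S,7aR)-6-{[(tert-butyldiphenylsilyl)oxy]methyl}-5-[(2S)-5-[(tert-butyldiphenylsilyl)oxy]pentan-2-yl]-4-hydroxy-3-methylidene-3a,4,7,7a-tetrahydro-1-benzofuran-2(3H)-one | C=C1C(=O)O[C@@H]2CC(CO[Si](c3ccccc3)(c3ccccc3)C(C)(C)C)=C([C@@H](C)CCCO[Si](c3ccccc3)(c3ccccc3)C(C)(C)C)[C@@H](O)[C@H]12 | intermediate
27 | (2Z)-2-methylbut-2-enoic acid (angelic acid) | C/C=C(/C)C(=O)O | starting material
28 | (2Z)-2-methylbut-2-enoic 2,4,6-trichlorobenzoic anhydride | C/C=C(/C)C(=O)OC(=O)c1c(Cl)cc(Cl)cc1Cl | intermediate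
29 | [(3aR,4S,7aR)-6-{[(tert-butyldiphenylsilyl)oxy]methyl}-5-[(2S)-5-[(tert-butyldiphenylsilyl)oxy]pentan-2-yl]-3-methylidene-2-oxo-2,3,3a,4,7,7a-hexahydro-1-benzofuran-4-yl] (2Z)-2-methylbut-2-enoate | C=C1C(=O)O[C@@H]2CC(CO[Si](c3ccccc3)(c3ccccc3)C(C)(C)C)=C([C@@H](C)CCCO[Si](c3ccccc3)(c3ccccc3)C(C)(C)C)[C@@H](OC(=O)/C(C)=C\C)[C@H]12 | intermediate
30 | eriolangin, [(3aR,4S,7aR)-6-(hydroxymethyl)-5-[(2S)-5-hydroxypentan-2-yl]-3-methylidene-2-oxo-2,3,3a,4,7,7a-hexahydro-1-benzofuran-4-yl] (2Z)-2-methylbut-2-enoate | C=C1C(=O)O[C@@H]2CC(CO)=C([C@@H](C)CCCO)[C@@H](OC(=O)/C(C)=C\C)[C@H]12 | target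

## Step count and weak points

Total step count: 24. Longest linear sequence: 24 steps (1 → 30); all other inputs are bought.

Steps most likely to fail:

Step 8 (Claisen ring closure). The β-silyloxy ketone can lose silanol by E1cB if the enolate equilibrates, and the 5-silyloxy-1,3-dione can then aromatise. Fallback: setting out from 9, the methyl ester alone is hydrolysed (Me3SnOH, 1,2-dichloroethane, 70 °C) to the keto acid F1. This is converted (C6F5OH, EDC·HCl, CH2Cl2) into the pentafluorophenyl ester F2. Soft enolisation of the methyl ketone (MgBr2·OEt2, iPr2NEt, CH2Cl2, rt) then brings about intramolecular C-acylation without any strong base, and the route is rejoined at 10.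

Step 13 (O-triflation). The two enol oxygens differ only by the substitution of the neighbouring ring carbon, so a mixture of regioisomeric triflates is possible. Fallback: setting out from 15, the tert-butyl ester is cleaved (ZnBr2, CH2Cl2) to the acid F3. Its carboxyl can reach only the enol oxygen next to its own ring carbon, so dehydration (EDC·HCl, CH2Cl2) gives the single enol lactone F4, in which the other carbonyl is the only ketone. Me2S=CH2 (from Me3SI and n-BuLi, THF, −10 °C) adds to that ketone to give the spiro-epoxide F5. K2CO3 in MeOH opens the enol lactone to a methyl ester enolate, which expels the epoxide oxygen (E1cB) to give the hydroxymethyl enone methyl ester F6, now with fixed regiochemistry. Silylation (TBDPSCl, imidazole) gives the bis-TBDPS enone F7, HF·pyridine gives the β-hydroxy enone F8, and Me4NBH(OAc)3 gives the anti-diol methyl ester F9. Lactonisation of F9 (K2CO3, MeOH) rejoins the route at 21.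

Step 23 (angelate esterification). The secondary allylic alcohol is hindered, and forcing conditions isomerise angelate to tiglate. Fallback: setting out from 26, esterification with 2-[bis(2,2,2-trifluoroethoxy)phosphoryl]propanoic acid (DCC, cat. DMAP, CH2Cl2) gives the phosphonate ester F10. Still–Gennari olefination (KN(SiMe3)2, 18-crown-6, THF, −78 °C, then acetaldehyde) builds the (Z)-2-methylbut-2-enoate on the molecule and rejoins the route at 29.

## Further compounds

F1 | step 8 | (2R)-4-(tert-butoxy)-2-[(1R)-1-[(tert-butyldimethylsilyl)oxy]-3-oxobutyl]-4-oxobutanoic acid | CC(=O)C[C@@H](O[Si](C)(C)C(C)(C)C)[C@@H](CC(=O)OC(C)(C)C)C(=O)O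
F2 | step 8 | 4-tert-butyl 1-(pentafluorophenyl) (2R)-2-[(1R)-1-[(tert-butyldimethylsilyl)oxy]-3-oxobutyl]butanedioate | CC(=O)C[C@@H](O[Si](C)(C)C(C)(C)C)[C@@H](CC(=O)OC(C)(C)C)C(=O)Oc1c(F)c(F)c(F)c(F)c1F
F3 | step 13 | 2-[(1R,6R)-6-[(tert-butyldimethylsilyl)oxy]-3-[(2S)-5-[(tert-butyldiphenylsilyl)oxy]pentan-2-yl]-4-hydroxy-2-oxocyclohex-3-en-1-yl]acetic acid | O=C1[C@H](CC(=O)O)[C@H](O[Si](C)(C)C(C)(C)C)CC(O)=C1[C@@H](C)CCCO[Si](c2ccccc2)(c2ccccc2)C(C)(C)C
F4 | step 13 | (3aR,4R)-4-[(tert-butyldimethylsilyl)oxy]-7-[(2S)-5-[(tert-butyldiphenylsilyl)oxy]pentan-2-yl]-3a,4-dihydro-1-benzofuran-2,6(3H,5H)-dione | O=C1C[C@@H]2[C@H](O[Si](C)(C)C(C)(C)C)CC(=O)C([C@@H](C)CCCO[Si](c3ccccc3)(c3ccccc3)C(C)(C)C)=C2O1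
F5 | step 13 | (3aR,4R)-4-[(tert-butyldimethylsilyl)oxy]-7-[(2S)-5-[(tert-butyldiphenylsilyl)oxy]pentan-2-yl]-3,3a,4,5-tetrahydro-2H-spiro[1-benzofuran-6,2'-oxiran]-2-one (both spiro epimers) | O=C1C[C@@H]2[C@H](O[Si](C)(C)C(C)(C)C)CC3(CO3)C([C@@H](C)CCCO[Si](c4ccccc4)(c4ccccc4)C(C)(C)C)=C2O1
F6 | step 13 | methyl 2-[(1R,6R)-6-[(tert-butyldimethylsilyl)oxy]-3-[(2S)-5-[(tert-butyldiphenylsilyl)oxy]pentan-2-yl]-4-(hydroxymethyl)-2-oxocyclohex-3-en-1-yl]acetate | O=C1[C@H](CC(=O)OC)[C@H](O[Si](C)(C)C(C)(C)C)CC(CO)=C1[C@@H](C)CCCO[Si](c2ccccc2)(c2ccccc2)C(C)(C)C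
F7 | step 13 | methyl 2-[(1R,6R)-6-[(tert-butyldimethylsilyl)oxy]-4-{[(tert-butyldiphenylsilyl)oxy]methyl}-3-[(2S)-5-[(tert-butyldiphenylsilyl)oxy]pentan-2-yl]-2-oxocyclohex-3-en-1-yl]acetate | O=C1[C@H](CC(=O)OC)[C@H](O[Si](C)(C)C(C)(C)C)CC(CO[Si](c2ccccc2)(c2ccccc2)C(C)(C)C)=C1[C@@H](C)CCCO[Si](c2ccccc2)(c2ccccc2)C(C)(C)C
F8 | step 13 | methyl 2-[(1R,6R)-4-{[(tert-butyldiphenylsilyl)oxy]methyl}-3-[(2S)-5-[(tert-butyldiphenylsilyl)oxy]pentan-2-yl]-6-hydroxy-2-oxocyclohex-3-en-1-yl]acetate | O=C1[C@H](CC(=O)OC)[C@H](O)CC(CO[Si](c2ccccc2)(c2ccccc2)C(C)(C)C)=C1[C@@H](C)CCCO[Si](c2ccccc2)(c2ccccc2)C(C)(C)C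
F9 | step 13 | methyl 2-[(1R,2S,6R)-4-{[(tert-butyldiphenylsilyl)oxy]methyl}-3-[(2S)-5-[(tert-butyldiphenylsilyl)oxy]pentan-2-yl]-2,6-dihydroxycyclohex-3-en-1-yl]acetate | O[C@H]1[C@H](CC(=O)OC)[C@H](O)CC(CO[Si](c2ccccc2)(c2ccccc2)C(C)(C)C)=C1[C@@H](C)CCCO[Si](c2ccccc2)(c2ccccc2)C(C)(C)C
F10 | step 23 | [(3aR,4S,7aR)-6-{[(tert-butyldiphenylsilyl)oxy]methyl}-5-[(2S)-5-[(tert-butyldiphenylsilyl)oxy]pentan-2-yl]-3-methylidene-2-oxo-2,3,3a,4,7,7a-hexahydro-1-benzofuran-4-yl] 2-[bis(2,2,2-trifluoroethoxy)phosphoryl]propanoate (both epimers at the phosphonate carbon) | C=C1C(=O)O[C@@H]2CC(CO[Si](c3ccccc3)(c3ccccc3)C(C)(C)C)=C([C@@H](C)CCCO[Si](c3ccccc3)(c3ccccc3)C(C)(C)C)[C@@H](OC(=O)C(C)P(=O)(OCC(F)(F)F)OCC(F)(F)F)[C@H]12
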